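**Retrosynthetic overview**
1. Ring B is closed last, by ring-closing metathesis (RCM) across the O–O tether of an acyclic mixed allyl peroxyketal (propene lost). The ketal carbon C6 is then settled by acid/MeOH anomerisation with separation and recycling.
2. That peroxyketal comes from trans-peroxyketalisation of a vinyl ketone dimethyl ketal (ring A already present) with methyl (3R,4E)-3-hydroperoxyhex-4-enoate. Its C3 is set by iminium-catalysed 1,4-peroxidation of sorbaldehyde.
3. Ring A is closed first, by RCM of an acyclic bis(allylic) dialkyl peroxide (ethene lost). No singlet-oxygen cycloaddition is used for either ring.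
4. Both ring A stereocentres (C10, C13) are made as C–OO bonds by palladacycle-catalysed enantioselective SN2′ peroxidation of (Z)-allylic trichloroacetimidates, one catalyst enantiomer per centre.
5. The middle fragment is assembled from THP-protected propargyl alcohol, 1,3-dibromopropane and lithiated methoxyallene (a masked vinyl ketone).

Assumption: locants count along the C16 chain from the ester carbon (C3 R and C6 S in ring B; C10 R and C13 S in ring A); the facial sense of the COP palladacycle and of the prolinol catalyst is taken from their accepted models, and the catalyst enantiomer is exchanged if the first configurational check (reduction of the peroxide to the known allylic alcohol) disagrees.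

**Step 1**
Reactants: 1 2,3-dimethylbut-2-ene
Product: 4 2-hydroperoxy-2-methoxypropane, via 4,4,5,5-tetramethyl-1,2,3-trioxolane 2 (not isolated), via propan-2-one O-oxide 3 (not isolated)
Conditions: O3, MeOH/CH2Cl2 (1:4), −78 °C; N2 purge, warm to 0 °C
Reagents that add atoms: ozone ([O-][O+]=O); methanol (CO)
Why: Criegee ozonolysis in methanol, in which the primary ozonide of the symmetrical alkene cleaves to acetone and acetone O-oxide and the carbonyl oxide is trapped by MeOH as the hydroperoxy ketal, a base-stable and acid-removable carrier of one OOH unit.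

**Step 2**
Reactants: 5 (2Z)-hex-2-en-1-ol
Product: 6 (2Z)-hex-2-en-1-yl 2,2,2-trichloroethanimidate
Conditions: Cl3CCN, DBU (0.1 equiv), CH2Cl2, 0 °C
Reagents that add atoms: trichloroacetonitrile (ClC(Cl)(Cl)C#N)
Why: base-catalysed addition of the allylic alcohol to the nitrile (trichloroacetimidate formation) leaves the Z-alkene untouched.

**Step 3**
Reactants: 6 (2Z)-hex-2-en-1-yl 2,2,2-trichloroethanimidate and 4 2-hydroperoxy-2-methoxypropane
Product: 7 (3S)-3-[(2-methoxypropan-2-yl)peroxy]hex-1-ene
Conditions: [(Sp,R)-COP-OAc]2, i.e. [Pd(μ-OAc)(C39H33CoNO)]2, C82H72Co2N2O6Pd2 (2 mol%), 4 (3 equiv), CH2Cl2, 23→38 °C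
Reagents that add atoms: none
Why: Proposed new method: enantioselective SN2′ allylic peroxidation under divalent-palladium catalysis, in which the imidate nitrogen anchors the palladacycle on one face of the Z-alkene, the hydroperoxide (pKa about 12, α-effect oxygen nucleophile) attacks C3 anti to Pd and β-elimination of trichloroacetamide releases the branched peroxide while Pd stays divalent (no phosphine or low-valent metal that could reduce O–O), so C13 is set as (S) by catalyst control; the closest known reaction is the same palladacycle-catalysed SN2′ substitution of (Z)-allylic trichloroacetimidates by carboxylic acids and phenols, which gives branched allylic esters and aryl ethers in high ee.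

**Step 4**
Reactants: 7 (3S)-3-[(2-methoxypropan-2-yl)peroxy]hex-1-ene
Product: 8 (3S)-3-hydroperoxyhex-1-ene
Conditions: AcOH/THF/H2O (4:2:1), 23 °C; kept cold as a CH2Cl2 solution with a trace of BHT
Reagents that add atoms: none
Why: mild acid hydrolysis of the monoperoxyketal (perketal deprotection) frees the allylic hydroperoxide without touching the C13–O bond, so (S) is retained.

**Step 5**
Reactants: 9 2-(prop-2-yn-1-yloxy)oxane and 10 1,3-dibromopropane
Product: 12 2-[(6-bromohex-2-yn-1-yl)oxy]oxane, via [3-(oxan-2-yloxy)prop-1-yn-1-yl]lithium 11 (not isolated)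
Conditions: n-BuLi, THF, −78 °C; then 10 (4 equiv), DMPU, −78→23 °C
Reagents that add atoms: none
Why: SN2 alkylation of a lithium acetylide, with excess dibromide suppressing double alkylation.

**Step 6**
Reactants: 12 2-[(6-bromohex-2-yn-1-yl)oxy]oxane
Product: 13 2-{[(2Z)-6-bromohex-2-en-1-yl]oxy}oxane
Conditions: H2 (1 atm), Lindlar catalyst (Pd/CaCO3 poisoned with Pb(OAc)2), quinoline, EtOAc, 23 °C
Reagents that add atoms: none
Why: Lindlar semi-hydrogenation (syn addition of H2) gives the Z-alkene required by the later SN2′ step and leaves the primary bromide intact.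

**Step 7**
Reactants: 14 methoxyallene (1-methoxypropa-1,2-diene) and 13 2-{[(2Z)-6-bromohex-2-en-1-yl]oxy}oxane
Product: 16 2-{[(2Z)-7-methoxynona-2,7,8-trien-1-yl]oxy}oxane, via (1-methoxypropa-1,2-dien-1-yl)lithium 15 (not isolated)
Conditions: 14, n-BuLi, THF, −40 °C; then 13, −78→23 °C
Reagents that add atoms: none
Why: α-lithiation of methoxyallene and SN2 alkylation by the primary bromide installs C6 together with its future vinyl group as an allenyl ether (masked vinyl ketone).

**Step 8**
Reactants: 16 2-{[(2Z)-7-methoxynona-2,7,8-trien-1-yl]oxy}oxane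
Product: 18 (2Z)-7,7-dimethoxynona-2,8-dien-1-ol, via 2-{[(2Z)-7,7-dimethoxynona-2,8-dien-1-yl]oxy}oxane 17 (not isolated)
Conditions: PPTS (0.1 equiv), dry MeOH, 0→23 °C; Et3N quench
Reagents that add atoms: methanol (CO)
Why: acid-catalysed Markovnikov addition of methanol to the allenyl ether (protonation at the central allene carbon, capture of the methoxyallyl cation at the oxygen-bearing carbon) gives the vinyl ketone dimethyl ketal, and the same acid then methanolyses the THP acetal.

**Step 9**
Reactants: 18 (2Z)-7,7-dimethoxynona-2,8-dien-1-ol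
Product: 19 (2Z)-7,7-dimethoxynona-2,8-dien-1-yl 2,2,2-trichloroethanimidate
Conditions: Cl3CCN, DBU (0.1 equiv), CH2Cl2, 0 °C
Reagents that add atoms: trichloroacetonitrile (ClC(Cl)(Cl)C#N)
Why: trichloroacetimidate formation under catalytic base, to which the ketal and both alkenes are inert.

**Step 10**
Reactants: 19 (2Z)-7,7-dimethoxynona-2,8-dien-1-yl 2,2,2-trichloroethanimidate and 8 (3S)-3-hydroperoxyhex-1-ene
Product: 20 (3R)-3-{[(3S)-hex-1-en-3-yl]peroxy}-7,7-dimethoxynona-1,8-diene
Conditions: [(Rp,S)-COP-OAc]2, C82H72Co2N2O6Pd2 (3 mol%), 8 (1.5 equiv), CH2Cl2, 23→38 °C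
Reagents that add atoms: none
Why: Proposed new method: the palladacycle-catalysed SN2′ peroxidation of step 3, now with the secondary allylic hydroperoxide as nucleophile and the enantiomeric catalyst, so that anti attack on the Pd-bound Z-alkene followed by loss of trichloroacetamide forms C10 as (R) under catalyst control and gives the (10R,13S) peroxide that becomes cis in the ring; the closest known reaction type is the COP-catalysed SN2′ esterification and aryl-etherification of (Z)-allylic trichloroacetimidates.

**Step 11**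
Reactants: 20 (3R)-3-{[(3S)-hex-1-en-3-yl]peroxy}-7,7-dimethoxynona-1,8-diene
Product: 21 (3R,6S)-3-(4,4-dimethoxyhex-5-en-1-yl)-6-propyl-3,6-dihydro-1,2-dioxine
Conditions: second-generation Hoveyda–Grubbs catalyst RuCl2(H2IMes)(=CH–C6H4–2-OiPr), C31H38Cl2N2ORu (5 mol%), 1,4-benzoquinone (10 mol%), CH2Cl2 (5 mM), 40 °C
Reagents that add atoms: none
Why: Proposed new method: ring-closing metathesis across an O–O tether, in which the Ru alkylidene formed at one peroxy-allylic vinyl group closes on the other in a six-membered mode that the gauche C–O–O–C dihedral favours over the seven-membered carbocycle involving the hindered ketal vinyl group, the phosphine-free catalyst avoids phosphine reduction of O–O, benzoquinone suppresses Ru–H isomerisation, and no stereocentre is touched so the (10R,13S) peroxide gives the cis-3,6-disubstituted dioxine with loss of ethene; the closest known reactions are RCM of O-allyl-N-allylhydroxylamines to 3,6-dihydro-1,2-oxazines and of diallyl ethers, and cross-metathesis run on substrates that carry dialkyl peroxides.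

**Step 12**
Reactants: 22 (2E,4E)-hexa-2,4-dienal and 4 2-hydroperoxy-2-methoxypropane
Product: 23 (3R,4E)-3-[(2-methoxypropan-2-yl)peroxy]hex-4-enal
Conditions: (R)-2-[diphenyl(trimethylsilyloxy)methyl]pyrrolidine (20 mol%), 4-nitrobenzoic acid (20 mol%), 4 (1.5 equiv), toluene, 0 °C
Reagents that add atoms: none
Why: iminium-ion-catalysed enantioselective conjugate peroxidation of an enal (organocatalytic oxa-Michael addition of a hydroperoxide), in which the dienal reacts at C3 (1,4) as in the organocatalytic epoxidation of 2,4-dienals, the CPh2OTMS group of the (R)-catalyst blocks one face of the s-trans E-iminium ion so that the peroxide oxygen arrives on the other face to give (3R), and the acid co-catalyst protonates the enamine before it can close to an epoxide.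

**Step 13**
Reactants: 23 (3R,4E)-3-[(2-methoxypropan-2-yl)peroxy]hex-4-enal
Product: 24 (3R,4E)-3-[(2-methoxypropan-2-yl)peroxy]hex-4-enoic acid
Conditions: NaClO2, NaH2PO4, 2-methylbut-2-ene, t-BuOH/H2O, 0 °C (crude aldehyde used at once)
Reagents that add atoms: sodium chlorite ([Na+].[O-]Cl=O)
Why: Pinnick oxidation at about pH 4 converts the aldehyde to the acid without touching the peroxyketal, the propenyl group or C3, and removes the aldehyde before it can lose the β-peroxy group by retro-oxa-Michael reaction.

**Step 14**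
Reactants: 24 (3R,4E)-3-[(2-methoxypropan-2-yl)peroxy]hex-4-enoic acid
Product: 25 methyl (3R,4E)-3-[(2-methoxypropan-2-yl)peroxy]hex-4-enoate
Conditions: TMSCHN2, MeOH/toluene (1:4), 0 °C
Reagents that add atoms: (trimethylsilyl)diazomethane (C[Si](C)(C)C=[N+]=[N-])
Why: methyl esterification by diazomethane generated in situ is neutral, so base-induced β-elimination of the peroxide is avoided.

**Step 15**
Reactants: 25 methyl (3R,4E)-3-[(2-methoxypropan-2-yl)peroxy]hex-4-enoate
Product: 26 methyl (3R,4E)-3-hydroperoxyhex-4-enoate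
Conditions: AcOH/THF/H2O (4:2:1), 23 °C
Reagents that add atoms: none
Why: perketal hydrolysis as in step 4 frees the secondary hydroperoxide, leaving the ester and the C3 configuration unaffected.

**Step 16**
Reactants: 21 (3R,6S)-3-(4,4-dimethoxyhex-5-en-1-yl)-6-propyl-3,6-dihydro-1,2-dioxine and 26 methyl (3R,4E)-3-hydroperoxyhex-4-enoate
Product: 27 methyl (3R,4E)-3-({(3RS)-3-methoxy-6-[(3R,6S)-6-propyl-3,6-dihydro-1,2-dioxin-3-yl]hex-1-en-3-yl}peroxy)hex-4-enoate (about 1:1 mixture of the two epimers at the peroxyketal carbon C6)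
Conditions: PPTS (10 mol%), 26 (2 equiv), 5 Å molecular sieves, CH2Cl2, 0→23 °C; solid NaHCO3 quench
Reagents that add atoms: none
Why: acid-catalysed trans-peroxyketalisation, in which one OMe of the allylic dimethyl ketal leaves to give the methoxyallyl cation and the hydroperoxide captures it at the oxygen-bearing carbon (driven by sieving out MeOH and by excess 26), joins the two halves through C3–O–O–C6 without touching C3, C10 or C13, while C6 forms without control so that 27 is the epimer pair, which is acceptable because C6 is corrected in step 18.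

**Step 17**
Reactants: 27 methyl (3R,4E)-3-({(3RS)-3-methoxy-6-[(3R,6S)-6-propyl-3,6-dihydro-1,2-dioxin-3-yl]hex-1-en-3-yl}peroxy)hex-4-enoate
Product: 28 methyl 2-[(3R,6RS)-6-methoxy-6-{3-[(3R,6S)-6-propyl-3,6-dihydro-1,2-dioxin-3-yl]propyl}-3,6-dihydro-1,2-dioxin-3-yl]acetate (mixture of the two epimers at C6)
Conditions: second-generation Hoveyda–Grubbs catalyst RuCl2(H2IMes)(=CH–C6H4–2-OiPr), C31H38Cl2N2ORu (10 mol%), 1,4-benzoquinone (10 mol%), CH2Cl2 (5 mM), 40 °C; short SiO2 plug
Reagents that add atoms: none
Why: Proposed new method: RCM of a mixed allyl peroxyketal, in which the Ru alkylidene formed at the propenyl group on C3 closes on the vinyl group of the ketal carbon to give the six-membered 6-methoxy-3,6-dihydro-1,2-dioxine with loss of propene and without touching any stereocentre, so both C6 epimers of 27 cyclise and 28 keeps the epimer ratio; the closest known reaction is RCM of mixed allylic O,O-acetals made from alkoxyallenes to 2-alkoxy-3,6-dihydro-2H-pyrans, together with step 11.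

**Step 18**
Reactants: 28 methyl 2-[(3R,6RS)-6-methoxy-6-{3-[(3R,6S)-6-propyl-3,6-dihydro-1,2-dioxin-3-yl]propyl}-3,6-dihydro-1,2-dioxin-3-yl]acetate
Product: 29 methyl 2-[(3R,6S)-6-methoxy-6-{3-[(3R,6S)-6-propyl-3,6-dihydro-1,2-dioxin-3-yl]propyl}-3,6-dihydro-1,2-dioxin-3-yl]acetate (target)
Conditions: SiO2 chromatography (29 collected); the (6R) fraction: CSA (5 mol%), MeOH, 23 °C, solid NaHCO3 quench, re-chromatographed (two to three cycles)
Reagents that add atoms: methanol (CO)
Why: acid-catalysed anomerisation of the cyclic methoxy peroxyketal, in which reversible loss of methanol gives the ring peroxycarbenium ion (an oxygen-stabilised allyl cation) that re-adds MeOH at C6 from either face, interconverts the two C6 epimers (a ratio near 1:1 is expected because OMe can sit pseudoaxial in both), so that separating the (6S) compound and re-equilibrating the (6R) fraction funnels the material into 29 while C3, C10 and C13 stay fixed and the base-free quench avoids Kornblum–DeLaMare cleavage of the dioxines.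

**Compound list**
1 | 2,3-dimethylbut-2-ene | CC(C)=C(C)C | starting material
2 | 4,4,5,5-tetramethyl-1,2,3-trioxolane | CC1(C)OOOC1(C)C | intermediate
3 | propan-2-one O-oxide | CC(C)=[O+][O-] | intermediate
4 | 2-hydroperoxy-2-methoxypropane | COC(C)(C)OO | intermediate
5 | (2Z)-hex-2-en-1-ol | CCC/C=C\CO | starting material
6 | (2Z)-hex-2-en-1-yl 2,2,2-trichloroethanimidate | CCC/C=C\COC(=N)C(Cl)(Cl)Cl | intermediate
7 | (3S)-3-[(2-methoxypropan-2-yl)peroxy]hex-1-ene | CCC[C@H](OOC(C)(C)OC)C=C | intermediate
8 | (3S)-3-hydroperoxyhex-1-ene | CCC[C@H](OO)C=C | intermediate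
9 | 2-(prop-2-yn-1-yloxy)oxane (racemic THP acetal) | C#CCOC1CCCCO1 | starting material
10 | 1,3-dibromopropane | BrCCCBr | starting material
11 | [3-(oxan-2-yloxy)prop-1-yn-1-yl]lithium | [Li]C#CCOC1CCCCO1 | intermediate
12 | 2-[(6-bromohex-2-yn-1-yl)oxy]oxane | BrCCCC#CCOC1CCCCO1 | intermediate
13 | 2-{[(2Z)-6-bromohex-2-en-1-yl]oxy}oxane | BrCCC/C=C\COC1CCCCO1 | intermediate
14 | methoxyallene (1-methoxypropa-1,2-diene) | COC=C=C | starting material
15 | (1-methoxypropa-1,2-dien-1-yl)lithium | [Li]C(OC)=C=C | intermediate
16 | 2-{[(2Z)-7-methoxynona-2,7,8-trien-1-yl]oxy}oxane | C=C=C(OC)CCC/C=C\COC1CCCCO1 | intermediate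
17 | 2-{[(2Z)-7,7-dimethoxynona-2,8-dien-1-yl]oxy}oxane | C=CC(OC)(OC)CCC/C=C\COC1CCCCO1 | intermediate
18 | (2Z)-7,7-dimethoxynona-2,8-dien-1-ol | C=CC(OC)(OC)CCC/C=C\CO | intermediate
19 | (2Z)-7,7-dimethoxynona-2,8-dien-1-yl 2,2,2-trichloroethanimidate | C=CC(OC)(OC)CCC/C=C\COC(=N)C(Cl)(Cl)Cl | intermediate
20 | (3R)-3-{[(3S)-hex-1-en-3-yl]peroxy}-7,7-dimethoxynona-1,8-diene | CCC[C@@H](C=C)OO[C@@H](C=C)CCCC(OC)(OC)C=C | intermediate
21 | (3R,6S)-3-(4,4-dimethoxyhex-5-en-1-yl)-6-propyl-3,6-dihydro-1,2-dioxine | CCC[C@H]1C=C[C@@H](CCCC(OC)(OC)C=C)OO1 | intermediate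
22 | (2E,4E)-hexa-2,4-dienal | C/C=C/C=C/C=O | starting material
23 | (3R,4E)-3-[(2-methoxypropan-2-yl)peroxy]hex-4-enal | C/C=C/[C@@H](CC=O)OOC(C)(C)OC | intermediate
24 | (3R,4E)-3-[(2-methoxypropan-2-yl)peroxy]hex-4-enoic acid | C/C=C/[C@@H](CC(=O)O)OOC(C)(C)OC | intermediate
25 | methyl (3R,4E)-3-[(2-methoxypropan-2-yl)peroxy]hex-4-enoate | C/C=C/[C@@H](CC(=O)OC)OOC(C)(C)OC | intermediate
26 | methyl (3R,4E)-3-hydroperoxyhex-4-enoate | C/C=C/[C@@H](CC(=O)OC)OO | intermediate
27 | methyl (3R,4E)-3-({(3RS)-3-methoxy-6-[(3R,6S)-6-propyl-3,6-dihydro-1,2-dioxin-3-yl]hex-1-en-3-yl}peroxy)hex-4-enoate (mixture of the two epimers at the peroxyketal carbon C6) | CCC[C@H]1C=C[C@@H](CCCC(OC)(C=C)OO[C@@H](/C=C/C)CC(=O)OC)OO1 | intermediate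
28 | methyl 2-[(3R,6RS)-6-methoxy-6-{3-[(3R,6S)-6-propyl-3,6-dihydro-1,2-dioxin-3-yl]propyl}-3,6-dihydro-1,2-dioxin-3-yl]acetate (mixture of the two epimers at C6) | CCC[C@H]1C=C[C@@H](CCCC2(OC)C=C[C@@H](CC(=O)OC)OO2)OO1 | intermediate
29 | methyl 2-[(3R,6S)-6-methoxy-6-{3-[(3R,6S)-6-propyl-3,6-dihydro-1,2-dioxin-3-yl]propyl}-3,6-dihydro-1,2-dioxin-3-yl]acetate | CCC[C@H]1C=C[C@@H](CCC[C@@]2(OC)C=C[C@@H](CC(=O)OC)OO2)OO1 | target

**Step count and risk**
Total steps: 18. Longest linear sequence: 10 (steps 5, 6, 7, 8, 9, 10, 11, 16, 17 and 18, from 9 to 29).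

The three steps most likely to fail are steps 3, 10 and 11.

Step 3 is the first use of a hydroperoxide in the palladacycle SN2′ reaction. The hydroperoxide is about two pKa units less acidic than the phenols that are known to work, and divalent palladium may decompose it or divert the imidate into the competing [3,3] rearrangement. The fallback replaces the catalytic C–OO bond formation by a classical SN2 displacement on a sulfonate whose stereocentre is made with the established carboxylate version of the same catalyst. It sets out from 6 and comes back at 7. Imidate 6 with AcOH and [(Rp,S)-COP-OAc]2 in CH2Cl2 gives (3R)-hex-1-en-3-yl acetate F1. K2CO3 in MeOH gives (3R)-hex-1-en-3-ol F2. MsCl/Et3N at −30 °C gives (3R)-hex-1-en-3-yl methanesulfonate F3, used cold and crude. The cesium salt of 4 (CsOH·H2O, DMF, 0 °C) displaces the mesylate with inversion to give 7.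

Step 10 uses a hindered, chiral secondary allylic hydroperoxide as the nucleophile, so slow turnover and Pd-induced loss of 8 are the main dangers. The fallback again changes from catalytic SN2′ to stoichiometric SN2 with inversion. It sets out from 19 and comes back at 20. Imidate 19 with AcOH and [(Sp,R)-COP-OAc]2 gives (3S)-7,7-dimethoxynona-1,8-dien-3-yl acetate F4. K2CO3/MeOH gives (3S)-7,7-dimethoxynona-1,8-dien-3-ol F5. MsCl/Et3N at −30 °C gives (3S)-7,7-dimethoxynona-1,8-dien-3-yl methanesulfonate F6. The cesium peroxide of 8 (CsOH·H2O, DMF, 0 °C) then gives 20 with inversion at C10.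

Step 11 is the first metathesis next to an O–O bond. It can fail through O–O cleavage by the divalent ruthenium alkylidene, through Ru-promoted rearrangement of the dioxine once formed, or through competing seven-ring closure onto the ketal vinyl group. The fallback gives up metathesis for ring A and returns to oxygen transfer onto a diene, at the cost of catalyst control over C10 and C13. It sets out from 18 and comes back at 21, and also makes steps 2–4, 9 and 10 unnecessary. Alcohol 18 is oxidised with MnO2 in CH2Cl2 and isomerised with a trace of iodine to (2E)-7,7-dimethoxynona-2,8-dienal F7. Julia–Kocienski olefination with 5-(butane-1-sulfonyl)-1-phenyl-1H-tetrazole and KN(SiMe3)2 in THF at −78 °C gives (7E,9E)-3,3-dimethoxytrideca-1,7,9-triene F8. Photooxygenation (O2, hν, tetraphenylporphyrin, CH2Cl2, 0 °C) adds singlet oxygen suprafacially to the (E,E)-diene and gives the cis-dioxine as the racemate of 21 and (3S,6R)-3-(4,4-dimethoxyhex-5-en-1-yl)-6-propyl-3,6-dihydro-1,2-dioxine F9. Preparative chiral HPLC delivers 21. Step 17 is the same reaction type as step 11 but has the closer acetal precedent; this fallback does not cover it.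

**Further compounds**
F1 | step 3 | (3R)-hex-1-en-3-yl acetate | CCC[C@@H](OC(C)=O)C=C
F2 | step 3 | (3R)-hex-1-en-3-ol | CCC[C@@H](O)C=C
F3 | step 3 | (3R)-hex-1-en-3-yl methanesulfonate | CCC[C@@H](OS(C)(=O)=O)C=C
F4 | step 10 | (3S)-7,7-dimethoxynona-1,8-dien-3-yl acetate | CC(=O)O[C@H](C=C)CCCC(OC)(OC)C=C
F5 | step 10 | (3S)-7,7-dimethoxynona-1,8-dien-3-ol | O[C@H](C=C)CCCC(OC)(OC)C=C
F6 | step 10 | (3S)-7,7-dimethoxynona-1,8-dien-3-yl methanesulfonate | CS(=O)(=O)O[C@H](C=C)CCCC(OC)(OC)C=C
F7 | step 11 | (2E)-7,7-dimethoxynona-2,8-dienal | C=CC(OC)(OC)CCC/C=C/C=O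
F8 | step 11 | (7E,9E)-3,3-dimethoxytrideca-1,7,9-triene | CCC/C=C/C=C/CCCC(OC)(OC)C=C
F9 | step 11 | (3S,6R)-3-(4,4-dimethoxyhex-5-en-1-yl)-6-propyl-3,6-dihydro-1,2-dioxine | CCC[C@@H]1C=C[C@H](CCCC(OC)(OC)C=C)OO1
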